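Begin with an easy division: coupling partner charged over both substrates charged.

| setting | red | grey | ochre | flask |
|---|---|---|---|---|
| left-handed substrate | 0.021 M | 0.031 M | 0.041 M | 0.041 M |
| right-handed substrate | 0.021 M | 0.031 M | 0.041 M | 0.041 M |
| coupling partner | 0.082 M | 0.082 M | 0.082 M | 0.0820 M |
| protic impurity | 2.05 mM | 2.05 mM | 4.1 mM | 2.05 mM |
| free catalyst | 0.82 mM | 0.82 mM | 0.82 mM | 0.82 mM |
| remark | run made earlier | run made earlier | run made earlier |  |
| time |  |  |  | 10 d |

- red (time / d: left-handed product / %, right-handed product / %, left-handed substrate / %): 3.00: 49.8, 27.4, 0.4; 6.00: 48.0, 25.8, 1.5; 10.0: 49.0, 26.0, 1.5; 12.0: 48.5, 27.0, 1.7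
- grey (time / d: left-handed product / %, right-handed product / %, left-handed substrate / %): 3.00: 44.4, 18.5, 6.0; 6.00: 44.2, 19.2, 5.3; 10.0: 44.2, 18.9, 6.2; 12.0: 44.2, 18.8, 6.1
- ochre (time / d: left-handed product / %, right-handed product / %, left-handed substrate / %): 1.04: 37.4, 13.8, 13.2; 2.00: 37.9, 13.4, 12.3; 5.00: 36.9, 13.6, 12.2; 12.0: 36.8, 13.8, 12.6

(scatter of a reading: 0.5 percentage points)

- excess of left-handed product over right-handed product in the product at 5.0 h
- excess of left-handed product over right-handed product in the product at 10 d
- part of the left-handed substrate and right-handed substrate charged together that has reacted at 10 d

- free catalyst is single-handed; left-handed substrate and right-handed substrate are mirror images of each other, charged as a racemate, each of them at the stated concentration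
- the earlier runs were read with a standard deviation of 0.5 percentage points
- an excess is the difference of the two amounts in percent of their sum
- an excess is below zero if the other one leads

1. Apply the bench rule that one equivalent finishes a coupling. The flask's ratio is 1.00, so the rule promises full conversion.

2. Find its border. The red run's ratio is 1.95, yet its products add up to 75.0% at 10.0 d. The rule already fails there.

3. My working view: the impurity takes one coupling partner each. The rest goes two ways, to product and to loss, both first order in coupling partner. Hold the catalyst level fixed, divide the two rates and integrate. The share reaching product is k_product/(k_product + k_loss), and the coupling partner charge cancels.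

4. Read the reagent share, meaning product formed over coupling partner charged minus impurity charged. Take it from the ochre run, which has the flask's substrate and coupling partner charges. Its mean conversion is 50.9%, so the share reads 53.6%. The red run reads 39.4%, so the share is no constant: carry it only at a fixed substrate charge.

5. Apply it to the flask, which has half of the ochre run's impurity. My reckoning gives 52.2% reacted at 10 d.

6. Set beside it the forecast: an excess of 56% at 5.0 h, an excess of 46% at 10 d, and 52.5% reacted at 10 d. Its conversion differs slightly from mine, and it holds that “conversion stops because the catalyst dies”.

7. The flask gives an excess of 41.1% at 5.0 h, an excess of 45.4% at 10 d, and 52.0% reacted at 10 d.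

    free catalyst + left-handed substrate ⇌ catalyst intermediate A (K = 430 /M, k = 0.340 /M/s)
    free catalyst + right-handed substrate ⇌ catalyst intermediate B (K = 46.0 /M, k = 2.00 /M/s)
    coupling partner + catalyst intermediate A → free catalyst + left-handed product (k = 0.120 /M/s)
    coupling partner + catalyst intermediate B → free catalyst + right-handed product (k = 0.0510 /M/s)
    coupling partner → decomposed reagent (k = 4.50 × 10⁻⁵ /s)
    coupling partner + protic impurity → quenched reagent (k = 0.0280 /M/s)
    free catalyst → spent catalyst (k = 2.80 × 10⁻⁵ /s)

The flask's own share comes to 53.3%. At 1.00 d, the flask held 0.0230% of its coupling partner, while spent catalyst stood at 35.7% of the catalyst charged. The undoing of catalyst intermediate B into free catalyst and right-handed substrate is the main reason for the flask's excess of left-handed product at 10 d: with that undoing struck out, the excess reads −63.2% instead of 45.4%.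

In the neighbouring flask with 0.021 M of coupling partner, the share gives 12.4% reacted. The computed result is 14.6%.

Readings and results were computed from invented constants, and the scatter is random.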